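The carbocycle is cut at C4a–C8a and C6–C7. This uses the 1,3,5-oxygenation of the ring C4a/C5/C6/C7/C8/C8a: C8 (methyl, geranyl) is flanked by the C7 and C8a carbonyls, a dialkylmalonate in disguise, and C4a–C5–C6 plus the C6 prenyl chain is 6-methylhept-5-en-2-one. One operation joins the two: Claisen C-acylation of the ketone's methyl enolate by an acid chloride, then Dieckmann closure onto the neighbouring ester. It delivers the six-membered trione with C8 preset and no arene involved. The precursor is the enantiopure (S)-acid chloride methyl ester of 2-geranyl-2-methylmalonic acid. The pyranone ring (O1–C4) is annulated afterwards from (R)-3-hydroxybutanoic acid.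

Key step: step 4

Remark: chromane numbering of the target is used (O1, C2–C4, C4a, C5–C8, C8a); geranyl = (2E)-3,7-dimethylocta-2,6-dien-1-yl, prenyl = 3-methylbut-2-en-1-yl. Triones 8, 13 and 14 are tautomeric mixtures drawn as one enol. The structures (S)-5, (R)-8 and (2S,8R)-15 were checked and share one spatial arrangement at C8; the descriptor changes come from CIP priorities only, so nothing needed correcting.

Step 1
Reactants: 1 dimethyl 2-methylmalonate; 2 geranyl bromide
Product: 3 dimethyl 2-geranyl-2-methylmalonate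
Conditions: NaH (1.1 eq), THF, 0 °C; then 2, 0 °C → rt
Reagents that add atoms: none
Why: Malonic ester alkylation, in which the soft sodium enolate should displace the primary allylic bromide by SN2 without allylic transposition or loss of the E geometry, and the quaternary product cannot alkylate again.

Step 2
Reactants: 3 dimethyl 2-geranyl-2-methylmalonate
Product: 4 (2R,4E)-2-(methoxycarbonyl)-2,5,9-trimethyldeca-4,8-dienoic acid
Conditions: pig liver esterase, 0.1 M phosphate buffer pH 7.5, DMSO (10 vol%), 25 °C, pH-stat with 1 M NaOH; then 1 M HCl to pH 2, EtOAc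
Reagents that add atoms: water, O
Why: Enzymatic desymmetrisation of a prochiral 2-alkyl-2-methylmalonate, in which hydrolysis of the pro-S methoxycarbonyl group (the sense expected for long lipophilic chains in this substrate class) sets the quaternary stereocentre and stops at the mono-acid because the carboxylate is not a substrate.

Step 3
Reactants: 4 (2R,4E)-2-(methoxycarbonyl)-2,5,9-trimethyldeca-4,8-dienoic acid
Product: 5 methyl (2S,4E)-2-(chlorocarbonyl)-2,5,9-trimethyldeca-4,8-dienoate
Conditions: NaH (1.0 eq), THF, 0 °C; (COCl)2 (1.2 eq), DMF (cat.), 0 °C → rt; evaporate, hexane, filter, use at once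
Reagents that add atoms: oxalyl chloride, O=C(Cl)C(=O)Cl
Why: Acyl chloride formation from the sodium carboxylate through the Vilsmeier-type chloroiminium catalyst gives only gases and NaCl, so no free HCl can add to the trisubstituted alkenes, and the fully substituted α-carbon can neither racemise nor form a ketene.

Step 4
Reactants: 5 methyl (2S,4E)-2-(chlorocarbonyl)-2,5,9-trimethyldeca-4,8-dienoate; 6 6-methylhept-5-en-2-one
Product: 8 (2R)-2-geranyl-5-hydroxy-2-methyl-4-prenylcyclohex-4-ene-1,3-dione, via diketo ester 7 (not isolated)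
Conditions: 6 (2.2 eq), LDA (2.2 eq), THF, −78 °C; 5 in THF, −78 °C; then LDA (3.0 eq), −78 → 0 °C; 1 M HCl; NaHCO3 extraction and re-acidification
Reagents that add atoms: none
Why: The lithium enolate formed at the methyl group of 6 (future C4a) attacks the acid chloride carbonyl of 5 (future C8a) in a crossed Claisen C-acylation and the β-diketone 7 is held as its lithium diketonate; further LDA deprotonates the only other enolisable site, the CH2 that carries the prenyl residue (future C6), and this dianion carbon adds to the methyl ester (future C7) and expels methoxide. The closest known chemistry is the acylation of ketone enolates by malonyl half-ester chlorides followed by terminal acylation of a β-diketone dianion, the arene-free entry to 2,2-disubstituted cyclohexane-1,3,5-triones. The ring closes in a 6-(enolendo)-exo-trig Dieckmann mode and deprotonation of the acidic trione makes the closure irreversible. No new stereocentre arises and the existing one is inert, since C8 is fully substituted and a spectator to both C–C bond formations; the configuration of 5 reaches 8 intact provided the chloride carbon becomes C8a and the ester carbon C7. That regiochemistry should be secured by deprotonation of 6 at the methyl group at −78 °C with a hindered amide base, by the large reactivity gap between COCl and CO2Me, and by the neopentylic acyl chloride reacting preferentially with the unhindered terminal enolate over any internal enolate, which would deliver the C8 enantiomer. C- over O-acylation is favoured by the lithium counter-ion in THF at low temperature with the enolate in excess, and the second portion of LDA is added cold so that the diketonate does not lactonise onto the ester before the dianion forms.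

Step 5
Reactants: 9 (R)-3-hydroxybutanoic acid
Product: 11 (R)-3-[(tert-butyldimethylsilyl)oxy]butanoic acid, via silyl ester 10 (not isolated)
Conditions: TBSCl (2.3 eq), imidazole (5 eq), DMF, rt; then K2CO3, THF/H2O, rt; 1 M HCl to pH 4
Reagents that add atoms: tert-butyldimethylsilyl chloride (TBSCl), CC(C)(C)[Si](C)(C)Cl
Why: Imidazole-promoted silylation caps both OH groups and mild carbonate hydrolysis cleaves only the labile silyl ester, so the secondary silyl ether and the untouched stereocentre of the chiral-pool acid remain.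

Step 6
Reactants: 8 (2R)-2-geranyl-5-hydroxy-2-methyl-4-prenylcyclohex-4-ene-1,3-dione; 11 (R)-3-[(tert-butyldimethylsilyl)oxy]butanoic acid
Product: 13 (6R)-4-[(3R)-3-{[tert-butyl(dimethyl)silyl]oxy}butanoyl]-6-geranyl-3,5-dihydroxy-6-methyl-2-prenylcyclohexa-2,4-dien-1-one, via enol ester 12 (not isolated)
Conditions: 11 (1.2 eq), DCC (1.3 eq), DMAP (1.5 eq), CH2Cl2, 0 °C → rt
Reagents that add atoms: none
Why: Carbodiimide activation gives an enol ester that DMAP transfers from O to C (Steglich-type enol ester to β-triketone rearrangement, the standard C-acylation of cyclic 1,3-diones), and the acyl group should settle on C4a because only there is the product a chelated, enolisable triketone, whereas acylation at the prenylated C6 is reversible.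

Step 7
Reactants: 13 (6R)-4-[(3R)-3-{[tert-butyl(dimethyl)silyl]oxy}butanoyl]-6-geranyl-3,5-dihydroxy-6-methyl-2-prenylcyclohexa-2,4-dien-1-one
Product: 14 (6R)-6-geranyl-3,5-dihydroxy-4-[(3R)-3-hydroxybutanoyl]-6-methyl-2-prenylcyclohexa-2,4-dien-1-one
Conditions: HF·pyridine, pyridine, THF, 0 °C → rt
Reagents that add atoms: none
Why: Fluoride-driven desilylation with pyridine-buffered HF cleaves the Si–O bond under conditions too mild to dehydrate the β-hydroxy ketone or to cyclise the prenyl and geranyl alkenes onto the enols.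

Step 8
Reactants: 14 (6R)-6-geranyl-3,5-dihydroxy-4-[(3R)-3-hydroxybutanoyl]-6-methyl-2-prenylcyclohexa-2,4-dien-1-one
Product: 15 (2S,8R)-8-geranyl-5-hydroxy-2,8-dimethyl-6-prenyl-2,3-dihydro-4H-chromene-4,7(8H)-dione
Conditions: PPh3 (1.5 eq), DIAD (1.5 eq), THF (0.01 M), 0 °C → rt, 14 added to the preformed betaine
Reagents that add atoms: none
Why: Intramolecular Mitsunobu etherification, in which the acidic enol is the pronucleophile and O8a displaces the alkoxyphosphonium at C2 in a 6-exo-tet SN2 step with inversion, turning the (R)-carbinol into the (2S) centre; O8a is expected to react because the 5-OH stays locked in its hydrogen bond to the acyl carbonyl, which turns the side chain towards O8a, and any O5-closed isomer would be removed by chromatography.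

Compound list

1 | dimethyl 2-methylmalonate | COC(=O)C(C)C(=O)OC | starting material
2 | geranyl bromide, (2E)-1-bromo-3,7-dimethylocta-2,6-diene | CC(C)=CCC/C(C)=C/CBr | starting material
3 | dimethyl 2-[(2E)-3,7-dimethylocta-2,6-dien-1-yl]-2-methylmalonate | CC(C)=CCC/C(C)=C/CC(C)(C(=O)OC)C(=O)OC | intermediate
4 | (2R,4E)-2-(methoxycarbonyl)-2,5,9-trimethyldeca-4,8-dienoic acid | CC(C)=CCC/C(C)=C/C[C@@](C(O)=O)(C)C(=O)OC | intermediate
5 | methyl (2S,4E)-2-(chlorocarbonyl)-2,5,9-trimethyldeca-4,8-dienoate | CC(C)=CCC/C(C)=C/C[C@@](C(Cl)=O)(C)C(=O)OC | intermediate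
6 | 6-methylhept-5-en-2-one | CC(=O)CCC=C(C)C | starting material
7 | methyl (2R,4E)-2,5,9-trimethyl-2-(7-methyl-3-oxooct-6-enoyl)deca-4,8-dienoate, present as its lithium enolate | CC(C)=CCC/C(C)=C/C[C@@](C(=O)CC(=O)CCC=C(C)C)(C)C(=O)OC | intermediate
8 | (2R)-2-[(2E)-3,7-dimethylocta-2,6-dien-1-yl]-5-hydroxy-2-methyl-4-(3-methylbut-2-en-1-yl)cyclohex-4-ene-1,3-dione | CC(C)=CCC/C(C)=C/C[C@@]1(C)C(=O)C(CC=C(C)C)=C(O)CC1=O | intermediate
9 | (R)-3-hydroxybutanoic acid | C[C@@H](O)CC(=O)O | starting material
10 | tert-butyldimethylsilyl (R)-3-[(tert-butyldimethylsilyl)oxy]butanoate | C[C@@H](O[Si](C)(C)C(C)(C)C)CC(=O)O[Si](C)(C)C(C)(C)C | intermediate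
11 | (R)-3-[(tert-butyldimethylsilyl)oxy]butanoic acid | C[C@@H](O[Si](C)(C)C(C)(C)C)CC(=O)O | intermediate
12 | (4R)-4-[(2E)-3,7-dimethylocta-2,6-dien-1-yl]-4-methyl-2-(3-methylbut-2-en-1-yl)-3,5-dioxocyclohex-1-en-1-yl (3R)-3-[(tert-butyldimethylsilyl)oxy]butanoate (O5 enol ester; regioisomeric enol esters converge on 13) | CC(C)=CCC/C(C)=C/C[C@@]1(C)C(=O)C(CC=C(C)C)=C(OC(=O)C[C@@H](C)O[Si](C)(C)C(C)(C)C)CC1=O | intermediate
13 | (6R)-4-[(3R)-3-{[tert-butyl(dimethyl)silyl]oxy}butanoyl]-6-[(2E)-3,7-dimethylocta-2,6-dien-1-yl]-3,5-dihydroxy-6-methyl-2-(3-methylbut-2-en-1-yl)cyclohexa-2,4-dien-1-one | CC(C)=CCC/C(C)=C/C[C@@]1(C)C(=O)C(CC=C(C)C)=C(O)C(C(=O)C[C@@H](C)O[Si](C)(C)C(C)(C)C)=C1O | intermediate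
14 | (6R)-6-[(2E)-3,7-dimethylocta-2,6-dien-1-yl]-3,5-dihydroxy-4-[(3R)-3-hydroxybutanoyl]-6-methyl-2-(3-methylbut-2-en-1-yl)cyclohexa-2,4-dien-1-one | CC(C)=CCC/C(C)=C/C[C@@]1(C)C(=O)C(CC=C(C)C)=C(O)C(C(=O)C[C@@H](C)O)=C1O | intermediate
15 | (2S,8R)-8-[(2E)-3,7-dimethylocta-2,6-dien-1-yl]-5-hydroxy-2,8-dimethyl-6-(3-methylbut-2-en-1-yl)-2,3-dihydro-4H-chromene-4,7(8H)-dione | CC(C)=CCC/C(C)=C/C[C@@]1(C)C(=O)C(CC=C(C)C)=C(O)C2=C1O[C@@H](C)CC2=O | target

Total step count: 8. Longest linear sequence: 7 (steps 1, 2, 3, 4, 6, 7, 8); step 5 is a one-step side branch.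

Steps most likely to fail

Step 4. The acid chloride may acylate the enolate on oxygen. Proton exchange between the enolate and liberated ketone may move the enolate to the internal position, which leaks the C8 enantiomer. The diketonate may lactonise onto the ester before the dianion has formed. The fallback sets out from 5 and comes back at 8. Allyl acetoacetate is converted into its dianion (NaH, then n-BuLi, THF, 0 °C) and prenylated at the terminal carbon with prenyl bromide to prop-2-en-1-yl 7-methyl-3-oxooct-6-enoate F1. Its magnesium enolate (MgCl2, pyridine, CH2Cl2, 0 °C) is C-acylated by 5 at the doubly activated methylene, which can only become C4a, to give methyl (2R,4E)-2-{7-methyl-3-oxo-2-[(prop-2-en-1-yloxy)carbonyl]oct-6-enoyl}-2,5,9-trimethyldeca-4,8-dienoate F2. LDA (2.2 eq, THF, −78 → 0 °C) then generates the C6 carbanion, which closes onto the methyl ester to prop-2-en-1-yl (5R)-5-[(2E)-3,7-dimethylocta-2,6-dien-1-yl]-2,6-dihydroxy-5-methyl-3-(3-methylbut-2-en-1-yl)-4-oxocyclohexa-2,6-diene-1-carboxylate F3. Pd(PPh3)4 and morpholine in THF remove the allyl group and the resulting vinylogous β-keto acid loses CO2 to return 8.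

Step 8. Closure may run through O5 in place of O8a, or the activated carbinol may undergo β-elimination to the crotonoyl trione; either loss is irreversible. The fallback sets out from 8 and comes back at 15. Compound 8 is C-acylated at C4a with (E)-but-2-enoic acid under the conditions of step 6 to give (6R)-4-[(2E)-but-2-enoyl]-6-[(2E)-3,7-dimethylocta-2,6-dien-1-yl]-3,5-dihydroxy-6-methyl-2-(3-methylbut-2-en-1-yl)cyclohexa-2,4-dien-1-one F4. A cinchona-alkaloid-derived bifunctional catalyst (quinine or quinidine series, chosen for the 2S sense; toluene, low temperature) then effects the intramolecular 6-endo-trig oxa-Michael addition to 15. This addition is reversible, so an O5-closed adduct or a 2-epimer (a separable diastereomer) can be reopened to F4 with base and recycled, which the SN2 closure does not allow.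

Step 2. The enzyme may discriminate the two enantiotopic ester groups weakly or in the opposite sense, or turn over the lipophilic diester slowly. A small leak is tolerable, because the C8 enantiomer becomes a diastereomer from 13 onwards and can be removed there; poor or reversed selectivity is not. The fallback sets out from 2 and comes back at 4. 2,2,5-Trimethyl-1,3-dioxane-4,6-dione is opened with tert-butanol at reflux to 3-tert-butoxy-2-methyl-3-oxopropanoic acid F5, which bromodiphenylmethane and Et3N convert into tert-butyl diphenylmethyl 2-methylpropanedioate F6. F6 is geranylated with 2 under chiral phase-transfer catalysis (C2-symmetric binaphthyl-derived spiro quaternary ammonium bromide, antipode chosen for the sense drawn; 50% aq. KOH, toluene, −40 °C) to 1-tert-butyl 3-diphenylmethyl (2S)-2-[(2E)-3,7-dimethylocta-2,6-dien-1-yl]-2-methylpropanedioate F7. KOH in MeOH hydrolyses only the diphenylmethyl ester to (2S,4E)-2-(tert-butoxycarbonyl)-2,5,9-trimethyldeca-4,8-dienoic acid F8. MeI and K2CO3 in DMF give 1-tert-butyl 3-methyl (2S)-2-[(2E)-3,7-dimethylocta-2,6-dien-1-yl]-2-methylpropanedioate F9. TMSOTf and 2,6-lutidine (CH2Cl2, 0 °C, aqueous work-up) cleave the tert-butyl ester without acid strong enough to attack the alkenes and return 4.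

Further compounds

F1 | step 4 | prop-2-en-1-yl 7-methyl-3-oxooct-6-enoate | C=CCOC(=O)CC(=O)CCC=C(C)C
F2 | step 4 | methyl (2R,4E)-2-{7-methyl-3-oxo-2-[(prop-2-en-1-yloxy)carbonyl]oct-6-enoyl}-2,5,9-trimethyldeca-4,8-dienoate | CC(C)=CCC/C(C)=C/C[C@@](C(=O)C(C(=O)OCC=C)C(=O)CCC=C(C)C)(C)C(=O)OC
F3 | step 4 | prop-2-en-1-yl (5R)-5-[(2E)-3,7-dimethylocta-2,6-dien-1-yl]-2,6-dihydroxy-5-methyl-3-(3-methylbut-2-en-1-yl)-4-oxocyclohexa-2,6-diene-1-carboxylate | CC(C)=CCC/C(C)=C/C[C@@]1(C)C(=O)C(CC=C(C)C)=C(O)C(C(=O)OCC=C)=C1O
F4 | step 8 | (6R)-4-[(2E)-but-2-enoyl]-6-[(2E)-3,7-dimethylocta-2,6-dien-1-yl]-3,5-dihydroxy-6-methyl-2-(3-methylbut-2-en-1-yl)cyclohexa-2,4-dien-1-one | CC(C)=CCC/C(C)=C/C[C@@]1(C)C(=O)C(CC=C(C)C)=C(O)C(C(=O)/C=C/C)=C1O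
F5 | step 2 | 3-tert-butoxy-2-methyl-3-oxopropanoic acid | CC(C(=O)O)C(=O)OC(C)(C)C
F6 | step 2 | tert-butyl diphenylmethyl 2-methylpropanedioate | CC(C(=O)OC(C)(C)C)C(=O)OC(c1ccccc1)c1ccccc1
F7 | step 2 | 1-tert-butyl 3-diphenylmethyl (2S)-2-[(2E)-3,7-dimethylocta-2,6-dien-1-yl]-2-methylpropanedioate | CC(C)=CCC/C(C)=C/C[C@@](C(=O)OC(C)(C)C)(C)C(=O)OC(c1ccccc1)c1ccccc1
F8 | step 2 | (2S,4E)-2-(tert-butoxycarbonyl)-2,5,9-trimethyldeca-4,8-dienoic acid | CC(C)=CCC/C(C)=C/C[C@@](C(=O)OC(C)(C)C)(C)C(=O)O
F9 | step 2 | 1-tert-butyl 3-methyl (2S)-2-[(2E)-3,7-dimethylocta-2,6-dien-1-yl]-2-methylpropanedioate | CC(C)=CCC/C(C)=C/C[C@@](C(=O)OC(C)(C)C)(C)C(=O)OC
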